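Two things were asked of this flask, the target and the saturation at its end, and I had three earlier runs to read them from.

| flask | solid substrate | coupling partner | remark | time |
|---|---|---|---|---|
| eta | 0.033 M | 4 equiv | run made earlier |  |
| theta | 0.050 M | 4 equiv | run made earlier |  |
| zeta | 0.066 M | 8 equiv | run made earlier |  |
| flask | 0.066 M | 4.00 equiv |  | 2.0 h |

| run | time / min | target / % | dissolved substrate / % |
|---|---|---|---|
| eta | 20.0 | 28.6 | 0 |
| eta | 40.0 | 29.6 | 0 |
| eta | 60.0 | 28.4 | 0.3 |
| eta | 80.0 | 28.9 | 0.2 |
| eta | 90.0 | 29.0 | 0 |
| eta | 120 | 29.4 | 0 |
| theta | 10.0 | 21.8 | 0.7 |
| theta | 15.0 | 24.5 | 0 |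
| theta | 25.0 | 25.9 | 0.2 |
| theta | 40.0 | 25.6 | 0.2 |
| theta | 80.0 | 25.3 | 0 |
| theta | 120 | 25.8 | 0.4 |
| zeta | 25.0 | 31.0 | 0 |
| zeta | 50.0 | 31.1 | 0 |
| zeta | 80.0 | 31.2 | 0 |
| zeta | 90.0 | 30.7 | 0 |
| zeta | 120 | 30.9 | 0.4 |

(standard deviation of a reading: 0.3 percentage points)

- how much target there is at 2.0 h, in percent of the solid substrate charged
- concentration of dissolved substrate in solution at 2.0 h, in percent of saturation

- solid substrate is a solid; its amount is given per volume of the solution
- at the start none of the solid substrate is in solution
- dissolved substrate means what is dissolved; the solid is not counted in it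

I read the runs as a ladder of times. On the fastest rung stood the dissolved substrate: its highest reading in any run was 0.7%, against a scatter of 0.3 percentage points, so I took what dissolved to be used about as fast as it came. Next came the rise of the target, which in theta reached its plateau readings by 25.0 min, while zeta, at this flask's solid loading, read flat from 25.0 min. The last rung was that plateau, and since this flask's 2.0 h is longer than that rise, I expected it to stand there, with saturation near zero.

So I carried the partner share, the fraction of the charged coupling partner standing as target on the plateau: 6.41% in theta and 3.87% in zeta. This flask's partner per volume, 0.264 M, lies between theirs, so I supposed the share to follow partner per volume, although theta and zeta differ in both solid loading and equivalents, and took the power at which it fell between them, the falloff exponent 0.520. Eta's share read 7.25%, below the 7.96% this power gives, so I held it as a rough interpolation.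

share = theta's share × (flask's partner per volume / theta's)^(−exponent) = 5.55%

target = share × equivalents = 22.2%

The forecast gave 23.5% and 0%, with “target limited by selectivity against a competing loss”, and its target stands above mine.

The flask gave 22.2% of target, a share of 5.54%, and 0% of saturation.

    2 solid substrate → self-condensation product B (k = 0.0111 M⁻¹ min⁻¹)
    2 coupling partner → self-condensation product A (k = 0.0930 M⁻¹ min⁻¹)
    dissolved substrate + target → side product (k = 1220 M⁻¹ min⁻¹)
    coupling partner ⇌ dormant form (K = 0.280, k = 0.468 min⁻¹)
    dissolved substrate + coupling partner → target (k = 177 M⁻¹ min⁻¹)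
    solid substrate ⇌ dissolved substrate, rate k6*(cs6 - [dissolved substrate]) while solid is left; crystals form when [dissolved substrate] > cs6 (solubility = 40.0 mM, k = 0.0527 min⁻¹)

The neighbouring flask, like this one but with 10.0 equiv of coupling partner, lies past zeta's partner per volume: carrying zeta's share on with the exponent, I got a share of 3.45%, which makes 34.5% of target. That neighbour's target stands lower, at 33.4%, a share of 3.34%. In that neighbour the solid substrate, the limiting reagent, had 0% left at the end, and 7.6% of the coupling partner's charge remained unbound.

Readings and results stem from a simulated flask with made-up constants; scatter was added.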